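**Strategy**

The cyclopentane ring (C1–C5) and the neighbouring tertiary carbinol C10 of the trans-hydroazulene are traced back to an eudesmane: the photochemical rearrangement of the 4-methyl cross-conjugated dienone 1,2-dehydro-α-cyperone in aqueous acetic acid. In one operation C1–C5 bonding and C5–C10 cleavage contract the six-membered dienone ring to the cyclopentenone, enlarge ring B to the cycloheptane, and set C1–H and the C10 hydroxyl with the C7 isopropenyl group already in place. The resulting C3 enone then directs the rest: reductive enolate formation, a three-component union with a Boc-salicylaldehyde and i-BuMgBr through an ortho-quinone methide (C4 and C1′), deoxygenation, double formylation and MOM removal.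

Key step: step 4

Remark: guaiane numbering is used throughout (cyclopentane C1–C2–C3–C4–C5, cycloheptane C1–C10–C9–C8–C7–C6–C5, CH3-15 on C4, CH3-14 on C10, isopropenyl C11–C13 on C7, C1′ = benzylic carbon; the eudesmane precursors carry the same numbers), and commercial (+)-dihydrocarvone is assumed to be usable as its C2-epimer mixture because C2 is erased at the enamine stage.

**Route**

Step 1
Reactants: 1 (2R,5R)-2-methyl-5-(prop-1-en-2-yl)cyclohexan-1-one [(+)-dihydrocarvone]; 2 (R)-1-phenylethylamine; 3 pent-1-en-3-one (ethyl vinyl ketone)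
Product: 6 (2S,5R)-2-methyl-2-(3-oxopentyl)-5-(prop-1-en-2-yl)cyclohexan-1-one, via ketimine 4 (not isolated), via Michael adduct imine 5 (not isolated)
Conditions: 2, TsOH (cat.), toluene, reflux, Dean–Stark; then 3, THF, 40 °C; then 10% aq. AcOH, 23 °C
Reagents that add atoms: none
Why: Auxiliary-controlled Michael addition of a chiral imine through its more substituted secondary enamine tautomer (aza-ene-like chair transition state), in which the enone is expected to approach anti to the phenyl group, so that the (R)-amine places the 3-oxopentyl chain trans to the isopropenyl group (2S) against the intrinsic axial bias of the ring.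

Step 2
Reactants: 6 (2S,5R)-2-methyl-2-(3-oxopentyl)-5-(prop-1-en-2-yl)cyclohexan-1-one
Product: 7 (+)-α-cyperone, (4aS,7R)-1,4a-dimethyl-7-(prop-1-en-2-yl)-4,4a,5,6,7,8-hexahydronaphthalen-2(3H)-one
Conditions: NaOMe, MeOH, 23 → 65 °C
Reagents that add atoms: none
Why: Intramolecular aldol condensation (second stage of a Robinson annulation) should close ring A and create no new stereocentre.

Step 3
Reactants: 7 (+)-α-cyperone
Product: 8 1,2-dehydro-α-cyperone, (4aS,7R)-1,4a-dimethyl-7-(prop-1-en-2-yl)-5,6,7,8-tetrahydronaphthalen-2(4aH)-one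
Conditions: DDQ, dioxane, reflux
Reagents that add atoms: none
Why: DDQ dehydrogenation of a 4-en-3-one under neutral conditions should proceed through the C2 enol and hydride loss from C1 to the cross-conjugated 1,4-dien-3-one, as with 3-oxo-4-ene steroids, without touching a stereocentre.

Step 4
Reactants: 8 1,2-dehydro-α-cyperone
Product: 9 (1R,7R,10R)-10-hydroxyguaia-4,11-dien-3-one (1αH, 10α-OH, 10β-CH3, 7β-isopropenyl)
Conditions: hν (medium-pressure Hg lamp, Pyrex), AcOH–H2O (1:1), N2, 20 °C
Reagents that add atoms: water (O)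
Why: Excitation of dienone 8 should lead from the triplet to C1–C5 bonding and a bicyclo[3.1.0]hexenyl oxyallyl zwitterion in which C1, C5 and C10 form a cyclopropane, and O-protonation by acetic acid then gives a 3-hydroxyallyl cation whose C4 terminus opens the C5–C10 bond as water adds to C10. This is the santonin to isophotosantonic lactone rearrangement of 4-methyl cross-conjugated cyclohexadienones in aqueous acetic acid. The cyclopentenone ring is closed by the C1–C5 bond between the two β-carbons of the dienone, which expels C10 from the former six-membered ring, whereas the cycloheptane is not closed but arises when the internal cyclopropane bond C5–C10 breaks. At C1, ring B must stay cis-fused to the transient cyclopropane, so the C2–C4 bridge can fold only toward the face of the angular methyl and H1 ends α; at C10, water attacks anti to the departing C5 (inversion), which leaves 10α-OH and 10β-CH3, and C7 is untouched. The step needs cleavage of C5–C10 rather than of C1–C10 (spiro ketone) or the 1,4-shift to a lumiketone, and this is secured by the C4 methyl, which localises the positive charge next to C5, and by the acidic aqueous medium, which intercepts the zwitterion before it rearranges; irradiation is stopped at full conversion because 9 is itself photoactive.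

Step 5
Reactants: 9 (1R,7R,10R)-10-hydroxyguaia-4,11-dien-3-one
Product: 11 (1R,5S,7R,10R)-3,10-bis(trimethylsilyloxy)guaia-3,11-diene (1αH, 5βH), via dilithium enolate alkoxide 10 (not isolated)
Conditions: 9 added to Li (2.2 equiv), NH3(l)–THF, −78 °C; NH3 evaporated; then TMSCl, Et3N, THF, −78 → 0 °C
Reagents that add atoms: chlorotrimethylsilane, C[Si](C)(C)Cl
Why: Dissolving-metal (Birch-type) enone reduction with silyl trapping of the regiodefined C3–C4 enolate, in which the hydroxyl proton of 9 (relayed by NH3) is the single proton source and C5 should be protonated anti to H1 to give the trans-fused hydroazulene, the usual outcome for cyclopentenones whose β-carbon is a ring-fusion atom (for example Pauson–Khand-type bicyclo[5.3.0]decenones), while the isolated alkene is inert.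

Step 6
Reactants: 12 2,4,6-trihydroxybenzaldehyde
Product: 13 2-hydroxy-4,6-bis(methoxymethoxy)benzaldehyde
Conditions: MOMCl (2.1 equiv), K2CO3, acetone, 0 → 23 °C
Reagents that add atoms: chloromethyl methyl ether, COCCl
Why: Williamson-type O-alkylation (MOM protection) should take the para and one ortho hydroxyl, the second ortho hydroxyl being held back by its hydrogen bond to the formyl group.

Step 7
Reactants: 13 2-hydroxy-4,6-bis(methoxymethoxy)benzaldehyde
Product: 14 tert-butyl 2-formyl-3,5-bis(methoxymethoxy)phenyl carbonate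
Conditions: Boc2O, DMAP (5 mol %), MeCN, 23 °C
Reagents that add atoms: di-tert-butyl dicarbonate, CC(C)(C)OC(=O)OC(=O)OC(C)(C)C
Why: DMAP-catalysed O-acylation of the remaining phenol gives the aryl carbonate that later acts as an internal leaving-group donor.

Step 8
Reactants: 11 (1R,5S,7R,10R)-3,10-bis(trimethylsilyloxy)guaia-3,11-diene; 14 tert-butyl 2-formyl-3,5-bis(methoxymethoxy)phenyl carbonate
Product: 18 (1R,4S,5S,7R,10R)-4-[(1S)-1-(2-hydroxy-4,6-bis(methoxymethoxy)phenyl)-3-methylbutyl]-10-(trimethylsilyloxy)guai-11-en-3-one (side chain 4β, CH3 4α; C1′ has the spatial arrangement of the target), via lithium enolate 15 (not isolated), via carbonate phenoxide 16 (not isolated), via ortho-quinone methide 17 (not isolated)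
Conditions: MeLi, THF, 0 °C; 14, −78 °C; then i-BuMgBr (3 equiv), −78 → −20 °C; aq. NH4Cl
Reagents that add atoms: isobutylmagnesium bromide, CC(C)C[Mg]Br
Why: Aldol addition of the regiodefined enolate 15 should occur on the β face of C4 (anti to the C5–C6 bond), the aldolate is trapped by O-to-O Boc transfer (16), the magnesium phenoxide eliminates tert-butyl carbonate to the ortho-quinone methide 17, and 1,4-addition of the Grignard reagent to C1′ is expected from the face flanked by the C3 carbonyl and opposite the C5 methine, with the C4 methyl lying in the quinone methide plane to relieve allylic 1,3-strain, which corresponds to the C1′ configuration of the target.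

Step 9
Reactants: 18 the phenol ketone from step 8
Product: 19 (1R,4S,5S,7R,10R)-4-[(1S)-3-methyl-1-(2,4,6-tris(methoxymethoxy)phenyl)butyl]-10-(trimethylsilyloxy)guai-11-en-3-one
Conditions: NaH, MOMCl, DMF, 0 °C
Reagents that add atoms: chloromethyl methyl ether, COCCl
Why: O-alkylation of the sodium phenoxide (MOM protection) should take place on the open phenoxide–ketone form, which dominates over any hemiketal once the phenol is deprotonated.

Step 10
Reactants: 19 the tris-MOM ketone from step 9
Product: 21 (1R,4S,5S,7R,10R)-4-[(1R)-3-methyl-1-(2,4,6-tris(methoxymethoxy)phenyl)butyl]guai-11-en-10-ol, via hydrazone 20 (not isolated)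
Conditions: N2H4·H2O, KOH, diethylene glycol, 130 °C, then 200 °C
Reagents that add atoms: none
Why: Wolff–Kishner reduction (Huang-Minlon procedure) of a cyclopentanone flanked by one quaternary carbon, comparable to camphor or a 17-oxo steroid, should proceed through hydrazone 20 with loss of N2, while the MOM ethers, the isopropenyl group and all stereocentres (C4 is quaternary) are stable to hot base and the silyl ether is cleaved by hydroxide.

Step 11
Reactants: 21 the deoxygenated tris-MOM alcohol from step 10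
Product: 23 5-[(1R)-1-[(1R,4S,5S,7R,10R)-10-hydroxyguai-11-en-4-yl]-3-methylbutyl]-2,4,6-tris(methoxymethoxy)benzene-1,3-dicarbaldehyde, via lithium aminoalkoxide 22 (not isolated)
Conditions: n-BuLi (2.2 equiv), TMEDA, THF, −20 °C; DMF (1.1 equiv), −78 °C; then n-BuLi, −40 °C; DMF; aq. NH4Cl
Reagents that add atoms: N,N-dimethylformamide, CN(C)C=O
Why: Directed ortho-metalation should lithiate each free ring position, which lies between two MOM ethers, and formylation with DMF gives the lithium aminoalkoxide 22, which masks the first aldehyde during the second lithiation–formylation.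

Step 12
Reactants: 23 the tris-MOM dialdehyde from step 11
Product: 24 5-[(1R)-1-[(1R,4S,5S,7R,10R)-10-hydroxyguai-11-en-4-yl]-3-methylbutyl]-2,4,6-trihydroxybenzene-1,3-dicarbaldehyde (target)
Conditions: aq. HCl (3 M), MeOH–THF, 23 °C
Reagents that add atoms: none
Why: Acid-catalysed acetal cleavage of the aryl MOM ethers is accelerated by the ortho formyl groups, so dilute acid at ambient temperature should spare the isopropenyl group and the tertiary alcohol.

**Compound list**

1 | (2R,5R)-2-methyl-5-(prop-1-en-2-yl)cyclohexan-1-one, (+)-dihydrocarvone | O=C1C[C@H](C(C)=C)CC[C@H]1C | starting material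
2 | (R)-1-phenylethylamine | C[C@@H](N)c1ccccc1 | starting material
3 | pent-1-en-3-one (ethyl vinyl ketone) | CCC(=O)C=C | starting material
4 | N-[(1R)-1-phenylethyl] ketimine of 1 | C[C@@H](N=C1C[C@H](C(C)=C)CC[C@H]1C)c1ccccc1 | intermediate (not isolated)
5 | N-[(1R)-1-phenylethyl] ketimine of 6 (Michael adduct) | C[C@@H](N=C1C[C@H](C(C)=C)CC[C@@]1(C)CCC(=O)CC)c1ccccc1 | intermediate (not isolated)
6 | (2S,5R)-2-methyl-2-(3-oxopentyl)-5-(prop-1-en-2-yl)cyclohexan-1-one | O=C1C[C@H](C(C)=C)CC[C@@]1(C)CCC(=O)CC | intermediate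
7 | (+)-α-cyperone, (4aS,7R)-1,4a-dimethyl-7-(prop-1-en-2-yl)-4,4a,5,6,7,8-hexahydronaphthalen-2(3H)-one | CC1=C2C[C@H](C(C)=C)CC[C@@]2(C)CCC1=O | intermediate
8 | 1,2-dehydro-α-cyperone, (4aS,7R)-1,4a-dimethyl-7-(prop-1-en-2-yl)-5,6,7,8-tetrahydronaphthalen-2(4aH)-one | CC1=C2C[C@H](C(C)=C)CC[C@@]2(C)C=CC1=O | intermediate
9 | (1R,7R,10R)-10-hydroxyguaia-4,11-dien-3-one | C=C(C)[C@@H]1CC[C@@](C)(O)[C@@H]2CC(=O)C(C)=C2C1 | intermediate
10 | dilithium (1R,5S,7R,10R)-guaia-3,11-diene-3,10-diolate | C=C(C)[C@@H]1CC[C@@](C)([O-])[C@@H]2CC([O-])=C(C)[C@H]2C1.[Li+].[Li+] | intermediate (not isolated)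
11 | (1R,5S,7R,10R)-3,10-bis(trimethylsilyloxy)guaia-3,11-diene | C=C(C)[C@@H]1CC[C@@](C)(O[Si](C)(C)C)[C@@H]2CC(O[Si](C)(C)C)=C(C)[C@H]2C1 | intermediate
12 | 2,4,6-trihydroxybenzaldehyde | O=Cc1c(O)cc(O)cc1O | starting material
13 | 2-hydroxy-4,6-bis(methoxymethoxy)benzaldehyde | O=Cc1c(O)cc(OCOC)cc1OCOC | intermediate
14 | tert-butyl 2-formyl-3,5-bis(methoxymethoxy)phenyl carbonate | O=Cc1c(OC(=O)OC(C)(C)C)cc(OCOC)cc1OCOC | intermediate
15 | lithium (1R,5S,7R,10R)-10-(trimethylsilyloxy)guaia-3,11-dien-3-olate | C=C(C)[C@@H]1CC[C@@](C)(O[Si](C)(C)C)[C@@H]2CC([O-])=C(C)[C@H]2C1.[Li+] | intermediate (not isolated)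
16 | lithium 2-[(tert-butoxycarbonyloxy)(3-oxo-10α-trimethylsilyloxy-1αH,5βH-guai-11-en-4β-yl)methyl]-3,5-bis(methoxymethoxy)phenoxide (C1′ epimers) | C=C(C)[C@@H]1CC[C@@](C)(O[Si](C)(C)C)[C@@H]2CC(=O)[C@](C)(C(OC(=O)OC(C)(C)C)c3c([O-])cc(OCOC)cc3OCOC)[C@H]2C1.[Li+] | intermediate (not isolated)
17 | 6-[(3-oxo-10α-trimethylsilyloxy-1αH,5βH-guai-11-en-4β-yl)methylidene]-3,5-bis(methoxymethoxy)cyclohexa-2,4-dien-1-one | C=C(C)[C@@H]1CC[C@@](C)(O[Si](C)(C)C)[C@@H]2CC(=O)[C@](C)(C=C3C(=O)C=C(OCOC)C=C3OCOC)[C@H]2C1 | intermediate (not isolated)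
18 | (1R,4S,5S,7R,10R)-4-[(1S)-1-(2-hydroxy-4,6-bis(methoxymethoxy)phenyl)-3-methylbutyl]-10-(trimethylsilyloxy)guai-11-en-3-one | C=C(C)[C@@H]1CC[C@@](C)(O[Si](C)(C)C)[C@@H]2CC(=O)[C@](C)([C@@H](CC(C)C)c3c(O)cc(OCOC)cc3OCOC)[C@H]2C1 | intermediate
19 | (1R,4S,5S,7R,10R)-4-[(1S)-3-methyl-1-(2,4,6-tris(methoxymethoxy)phenyl)butyl]-10-(trimethylsilyloxy)guai-11-en-3-one | C=C(C)[C@@H]1CC[C@@](C)(O[Si](C)(C)C)[C@@H]2CC(=O)[C@](C)([C@@H](CC(C)C)c3c(OCOC)cc(OCOC)cc3OCOC)[C@H]2C1 | intermediate
20 | hydrazone of (1R,4S,5S,7R,10R)-10-hydroxy-4-[(1R)-3-methyl-1-(2,4,6-tris(methoxymethoxy)phenyl)butyl]guai-11-en-3-one | C=C(C)[C@@H]1CC[C@@](C)(O)[C@@H]2CC(=NN)[C@](C)([C@@H](CC(C)C)c3c(OCOC)cc(OCOC)cc3OCOC)[C@H]2C1 | intermediate (not isolated)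
21 | (1R,4S,5S,7R,10R)-4-[(1R)-3-methyl-1-(2,4,6-tris(methoxymethoxy)phenyl)butyl]guai-11-en-10-ol | C=C(C)[C@@H]1CC[C@@](C)(O)[C@@H]2CC[C@](C)([C@@H](CC(C)C)c3c(OCOC)cc(OCOC)cc3OCOC)[C@H]2C1 | intermediate
22 | dilithium salt of the mono-formylation adduct of 21 (C10 alkoxide; aryl CH(O−)NMe2 at one free ring position) | C=C(C)[C@@H]1CC[C@@](C)([O-])[C@@H]2CC[C@](C)([C@@H](CC(C)C)c3c(OCOC)c(C([O-])N(C)C)c(OCOC)cc3OCOC)[C@H]2C1.[Li+].[Li+] | intermediate (not isolated)
23 | 5-[(1R)-1-[(1R,4S,5S,7R,10R)-10-hydroxyguai-11-en-4-yl]-3-methylbutyl]-2,4,6-tris(methoxymethoxy)benzene-1,3-dicarbaldehyde | C=C(C)[C@@H]1CC[C@@](C)(O)[C@@H]2CC[C@](C)([C@@H](CC(C)C)c3c(OCOC)c(C=O)c(OCOC)c(C=O)c3OCOC)[C@H]2C1 | intermediate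
24 | 5-[(1R)-1-[(1R,4S,5S,7R,10R)-10-hydroxyguai-11-en-4-yl]-3-methylbutyl]-2,4,6-trihydroxybenzene-1,3-dicarbaldehyde | C=C(C)[C@@H]1CC[C@@](C)(O)[C@@H]2CC[C@](C)([C@@H](CC(C)C)c3c(O)c(C=O)c(O)c(C=O)c3O)[C@H]2C1 | target

**Step count and risks**

Total step count: 12. Longest linear sequence: 10 steps (steps 1–5 and 8–12); the aryl fragment takes 2 steps (6 and 7).

The three steps most likely to fail:

First, step 8. The cascade may give poor facial selectivity at C1′ in the Grignard addition to 17, the Grignard reagent may attack the C3 ketone, or the hindered aldolate may revert before the Boc group moves. The fallback reverses the order of the two C–C bond formations and sets out from 14 and 11. Aldehyde 14 is first treated with i-BuMgBr (1.05 equiv, THF, −78 °C). Boc transfer and loss of tert-butyl carbonate then generate 3,5-bis(methoxymethoxy)-6-(3-methylbutylidene)cyclohexa-2,4-dien-1-one F1 in the presence of lithium enolate 15 (from 11 and MeLi), which adds in Michael fashion to C1′. The C4–C1′ bond is then formed last, C1′ is set by the pairing of enolate and quinone methide faces instead of by 1,2-induction, and the C3 ketone never meets the Grignard reagent. The route is rejoined at 18.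

Second, step 10. Hydrazone formation at the C3 carbonyl, which sits next to the fully substituted C4 with its large side chain, may be too slow, and prolonged heating in base may erode the MOM ethers. The fallback is a three-stage radical deoxygenation that sets out from 19.
- LiAlH4 (THF, 0 °C) should give (1R,4S,5S,7R,10R)-4-[(1R)-3-methyl-1-(2,4,6-tris(methoxymethoxy)phenyl)butyl]-10-(trimethylsilyloxy)guai-11-en-3-ol F2 (either C3 epimer serves).
- NaH, CS2 and MeI should convert it into the O-(guai-11-en-3-yl) S-methyl carbonodithioate F3; the C10 silyl ether keeps the tertiary alcohol out of this step.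
- Bu3SnH and AIBN in toluene at 110 °C (Barton–McCombie deoxygenation through a secondary C3 radical) should give (1R,4S,5S,7R,10R)-4-[(1R)-3-methyl-1-(2,4,6-tris(methoxymethoxy)phenyl)butyl]-10-(trimethylsilyloxy)guai-11-ene F4.
- K2CO3 in MeOH removes the silyl ether and the route is rejoined at 21.

Third, step 11. The second lithiation may stall next to the anionic aminoalkoxide, or metalation may stray to the allylic positions of the isopropenyl group. The fallback replaces deprotonation by halogen–lithium exchange and sets out from 21. NBS (2.1 equiv, MeCN, −20 °C) should brominate both activated ring positions by electrophilic aromatic substitution to give 3,5-dibromo-1-[(1R)-1-[(1R,4S,5S,7R,10R)-10-hydroxyguai-11-en-4-yl]-3-methylbutyl]-2,4,6-tris(methoxymethoxy)benzene F5. t-BuLi (5 equiv, THF, −78 °C) followed by DMF then formylates both positions, and the route is rejoined at 23.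

Further compounds
F1 | step 8 | 3,5-bis(methoxymethoxy)-6-(3-methylbutylidene)cyclohexa-2,4-dien-1-one | CC(C)CC=C1C(=O)C=C(OCOC)C=C1OCOC
F2 | step 10 | (1R,4S,5S,7R,10R)-4-[(1R)-3-methyl-1-(2,4,6-tris(methoxymethoxy)phenyl)butyl]-10-(trimethylsilyloxy)guai-11-en-3-ol (C3 epimers) | C=C(C)[C@@H]1CC[C@@](C)(O[Si](C)(C)C)[C@@H]2CC(O)[C@](C)([C@@H](CC(C)C)c3c(OCOC)cc(OCOC)cc3OCOC)[C@H]2C1
F3 | step 10 | O-[(1R,4S,5S,7R,10R)-4-[(1R)-3-methyl-1-(2,4,6-tris(methoxymethoxy)phenyl)butyl]-10-(trimethylsilyloxy)guai-11-en-3-yl] S-methyl carbonodithioate | C=C(C)[C@@H]1CC[C@@](C)(O[Si](C)(C)C)[C@@H]2CC(OC(=S)SC)[C@](C)([C@@H](CC(C)C)c3c(OCOC)cc(OCOC)cc3OCOC)[C@H]2C1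
F4 | step 10 | (1R,4S,5S,7R,10R)-4-[(1R)-3-methyl-1-(2,4,6-tris(methoxymethoxy)phenyl)butyl]-10-(trimethylsilyloxy)guai-11-ene | C=C(C)[C@@H]1CC[C@@](C)(O[Si](C)(C)C)[C@@H]2CC[C@](C)([C@@H](CC(C)C)c3c(OCOC)cc(OCOC)cc3OCOC)[C@H]2C1
F5 | step 11 | 3,5-dibromo-1-[(1R)-1-[(1R,4S,5S,7R,10R)-10-hydroxyguai-11-en-4-yl]-3-methylbutyl]-2,4,6-tris(methoxymethoxy)benzene | C=C(C)[C@@H]1CC[C@@](C)(O)[C@@H]2CC[C@](C)([C@@H](CC(C)C)c3c(OCOC)c(Br)c(OCOC)c(Br)c3OCOC)[C@H]2C1
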